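**Retrosynthetic overview**

1. The target is unmasked last from its C6 ethyl enol ether and tertiary silyl ether. The quaternary C3a comes from dearomative prenylation of a 5-acyl-2,3-dihydrobenzofuran-4-ol, with the prenyl group entering anti to the C2 substituent.
2. The C5 isobutyryl group is moved from the phenol oxygen to carbon (photo-Fries), and the side-chain oxirane comes from Shi epoxidation of the C7 prenyl group.
3. Key disconnection: the carbocycle is opened between C3a and C4 to a dienylketene, made from a vinylketene and ethoxyethyne by [2+2] and 4π ring opening. The enabling feature is the enol-ether double bond C7a=C3a inside the five-membered ring (O1 on C7a): it is the terminal 2π unit of the 6π closure, and C3a still carries H so the product aromatises.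
4. The oxolane ring (O1, C2, C3, C3a, C7a) is made first, by domino C-alkylation/5-exo O-cyclisation of a β-keto ester dianion with an (R)-epoxy tosylate from prenol.
5. Ring order: oxolane (step 3), benzene ring through the C3a–C4 bond (step 5), oxirane (step 7), dearomatisation (step 9).

Key step: step 5

Remark: the target is one enol form of a β-triketone; its tautomers interconvert, so the route aims at the triketone and the final SMILES shows the given enol.

**Step 1**
Reactants: 1 3-methylbut-2-en-1-ol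
Product: 3 [(2R)-3,3-dimethyloxiran-2-yl]methyl 4-methylbenzenesulfonate, via epoxy alcohol 2 (not isolated)
Conditions: Ti(OiPr)4 (cat.), D-(−)-diethyl tartrate (cat.), t-BuOOH, 4 Å MS, CH2Cl2, −20 °C; then TsCl, Et3N, DMAP (cat.), −10 °C
Reagents that add atoms: tert-butyl hydroperoxide CC(C)(C)OO; 4-methylbenzenesulfonyl chloride Cc1ccc(cc1)S(Cl)(=O)=O
Why: Sharpless asymmetric epoxidation with the D-(−)-tartrate ligand should give the (2R)-epoxy alcohol by reagent control, and tosylation in the same flask avoids isolating the water-soluble epoxy alcohol.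

**Step 2**
Reactants: 4 prop-2-en-1-yl 3-oxobutanoate; 5 1-bromo-3-methylbut-2-ene
Product: 6 prop-2-en-1-yl 2-acetyl-5-methylhex-4-enoate (racemic)
Conditions: NaH, THF, 0 °C to rt
Reagents that add atoms: none
Why: Acetoacetic ester C-alkylation of the sodium enolate with an allylic bromide; the new centre is racemic and becomes an sp2 carbon in step 3.

**Step 3**
Reactants: 6 prop-2-en-1-yl 2-acetyl-5-methylhex-4-enoate; 3 [(2R)-3,3-dimethyloxiran-2-yl]methyl 4-methylbenzenesulfonate
Product: 9 prop-2-en-1-yl 5-methyl-2-[(5S)-5-{2-[(triethylsilyl)oxy]propan-2-yl}oxolan-2-ylidene]hex-4-enoate (E/Z mixture), via epoxy keto ester 7 (not isolated), via hydroxy ester 8 (not isolated)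
Conditions: LDA (2.2 equiv), THF, −78 to 0 °C; then 3, −78 °C to rt; LiClO4, 45 °C; then TESOTf, −78 to 0 °C
Reagents that add atoms: triethylsilyl trifluoromethanesulfonate CC[Si](CC)(CC)OS(=O)(=O)C(F)(F)F
Why: Domino reaction of a β-keto ester dianion: the terminal carbanion displaces the primary tosylate (SN2), then the enolate oxygen opens the epoxide by 5-exo-tet attack at the secondary carbon with inversion (C-cyclisation would be a disfavoured 5-(enolendo)-exo-tet closure), which turns the (R)-epoxide carbon into the (S)-C5 of the oxolane; the tertiary alkoxide is silylated in the flask.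

**Step 4**
Reactants: 9 prop-2-en-1-yl 5-methyl-2-[(5S)-5-{2-[(triethylsilyl)oxy]propan-2-yl}oxolan-2-ylidene]hex-4-enoate
Product: 10 5-methyl-2-[(5S)-5-{2-[(triethylsilyl)oxy]propan-2-yl}oxolan-2-ylidene]hex-4-enoic acid
Conditions: Pd(PPh3)4 (cat.), morpholine, THF, rt; pH 5 buffer work-up
Reagents that add atoms: none
Why: Pd(0)-catalysed allyl transfer to morpholine (Tsuji–Trost deallylation) should free the acid under neutral conditions that spare the acid-labile enol ether and the silyl ether.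

**Step 5**
Reactants: 10 5-methyl-2-[(5S)-5-{2-[(triethylsilyl)oxy]propan-2-yl}oxolan-2-ylidene]hex-4-enoic acid; 11 ethoxyethyne
Product: 17 (2S)-6-ethoxy-7-(3-methylbut-2-en-1-yl)-2-{2-[(triethylsilyl)oxy]propan-2-yl}-2,3-dihydro-1-benzofuran-4-ol, via acid chloride 12 (not isolated), via vinylketene 13 (not isolated), via cyclobutenone 14 (not isolated), via dienylketene 15 (not isolated), via cyclohexadienone 16 (not isolated)
Conditions: 1-chloro-N,N,2-trimethylprop-1-en-1-amine, ClCH2CH2Cl, 0 °C to rt; then 11, Et3N, 0 °C to rt; then 80 °C (sealed vessel)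
Reagents that add atoms: none
Why: 1,4-Dehydrochlorination of the β-alkoxy enoyl chloride 12 at the γ-CH2 (C3 of the oxolane) gives vinylketene 13, whose ketene C=C adds ethoxyethyne in a [2+2] cycloaddition (ketene carbonyl carbon to the nucleophilic CH terminus of the ynol ether) to give 4-vinylcyclobutenone 14. At 80 °C 14 opens by reversible 4π-electrocyclic ring opening to dienylketene 15, and the six-membered ring is closed by a thermal disrotatory 6π-electrocyclisation in which the ketene carbon (future C4) bonds to the enol-ether β-carbon of the dihydrofuran (future C3a); tautomerisation of dienone 16 gives the phenol. This is the Danheiser benzannulation (vinylketene plus heteroatom-substituted alkyne), run with an acid chloride as the ketene source. No lasting stereocentre is created (C4 of 14 and the C3a–H centre of 16 are transient), and C2 is remote and untouched. The regiochemistry needed (ethoxy group at C6 next to the prenylated C7, free OH at C4, H at C5) follows from the polarity of the ketene/ynol ether pair, and only the ring-opened isomer of 15 with the dihydrofuranyl group cis to the ketene chain can cyclise, while the other returns to 14.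

**Step 6**
Reactants: 17 (2S)-6-ethoxy-7-(3-methylbut-2-en-1-yl)-2-{2-[(triethylsilyl)oxy]propan-2-yl}-2,3-dihydro-1-benzofuran-4-ol; 18 2-methylpropanoyl chloride
Product: 19 (2S)-6-ethoxy-7-(3-methylbut-2-en-1-yl)-2-{2-[(triethylsilyl)oxy]propan-2-yl}-2,3-dihydro-1-benzofuran-4-yl 2-methylpropanoate
Conditions: Et3N, DMAP (cat.), CH2Cl2, 0 °C
Reagents that add atoms: none
Why: DMAP-catalysed O-acylation of the phenol; the ester masks the phenol during the epoxidation and carries the acyl group that is moved to C5 in step 8.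

**Step 7**
Reactants: 19 (2S)-6-ethoxy-7-(3-methylbut-2-en-1-yl)-2-{2-[(triethylsilyl)oxy]propan-2-yl}-2,3-dihydro-1-benzofuran-4-yl 2-methylpropanoate
Product: 20 (2S)-7-{[(2R)-3,3-dimethyloxiran-2-yl]methyl}-6-ethoxy-2-{2-[(triethylsilyl)oxy]propan-2-yl}-2,3-dihydro-1-benzofuran-4-yl 2-methylpropanoate
Conditions: D-fructose-derived ketone catalyst, Oxone, K2CO3, Bu4NHSO4 (cat.), MeCN/dimethoxymethane/aq. Na2B4O7–EDTA buffer, 0 °C
Reagents that add atoms: Oxone (potassium peroxymonosulfate) [K+].[O-]S(=O)(=O)OO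
Why: Shi epoxidation: the chiral dioxirane should attack the only isolated trisubstituted alkene and give the (R)-oxirane by reagent control (spiro transition state), with no free phenol present to be oxidised.

**Step 8**
Reactants: 20 (2S)-7-{[(2R)-3,3-dimethyloxiran-2-yl]methyl}-6-ethoxy-2-{2-[(triethylsilyl)oxy]propan-2-yl}-2,3-dihydro-1-benzofuran-4-yl 2-methylpropanoate
Product: 21 1-[(2S)-7-{[(2R)-3,3-dimethyloxiran-2-yl]methyl}-6-ethoxy-4-hydroxy-2-{2-[(triethylsilyl)oxy]propan-2-yl}-2,3-dihydro-1-benzofuran-5-yl]-2-methylpropan-1-one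
Conditions: hν (254 nm, quartz), degassed cyclohexane, rt
Reagents that add atoms: none
Why: Photo-Fries rearrangement: homolysis of the aryl ester C–O bond and in-cage recombination at the only unsubstituted ortho carbon (C5) should give the hydrogen-bonded, photostable ortho-hydroxy ketone without touching a stereocentre.

**Step 9**
Reactants: 21 1-[(2S)-7-{[(2R)-3,3-dimethyloxiran-2-yl]methyl}-6-ethoxy-4-hydroxy-2-{2-[(triethylsilyl)oxy]propan-2-yl}-2,3-dihydro-1-benzofuran-5-yl]-2-methylpropan-1-one; 5 1-bromo-3-methylbut-2-ene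
Product: 22 (2S,3aS)-7-{[(2R)-3,3-dimethyloxiran-2-yl]methyl}-6-ethoxy-3a-(3-methylbut-2-en-1-yl)-5-(2-methylpropanoyl)-2-{2-[(triethylsilyl)oxy]propan-2-yl}-3,3a-dihydro-1-benzofuran-4(2H)-one
Conditions: NaH, toluene, 0 °C; then 5, 0 °C to rt
Reagents that add atoms: none
Why: Dearomative ortho C-alkylation of a sodium phenoxide in a non-polar solvent (contact ion pair) should put the prenyl group on C3a, and the electrophile should approach the planar ring carbon anti to the bulky C2 substituent (1,3-induction, as in the alkylation of γ-substituted butyrolactone enolates), which sets C3a with prenyl trans to the silyloxypropyl group.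

**Step 10**
Reactants: 22 (2S,3aS)-7-{[(2R)-3,3-dimethyloxiran-2-yl]methyl}-6-ethoxy-3a-(3-methylbut-2-en-1-yl)-5-(2-methylpropanoyl)-2-{2-[(triethylsilyl)oxy]propan-2-yl}-3,3a-dihydro-1-benzofuran-4(2H)-one
Product: 24 (2S,3aR)-7-{[(2R)-3,3-dimethyloxiran-2-yl]methyl}-4-hydroxy-2-(2-hydroxypropan-2-yl)-3a-(3-methylbut-2-en-1-yl)-5-(2-methylpropanoyl)-3,3a-dihydro-1-benzofuran-6(2H)-one, via hydroxy enol ether 23 (not isolated)
Conditions: TBAF, AcOH, THF, 0 °C to rt; then LiOH, THF/H2O, 0 °C; AcOH to pH 5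
Reagents that add atoms: lithium hydroxide [Li+].[OH-]
Why: Buffered fluoride cleaves the tertiary silyl ether, and hydroxide then replaces the ethoxy group of the doubly activated vinylogous ester by addition–elimination at C6 (vinylogous ester hydrolysis) to give the β-triketone; the weakly nucleophilic triketonate should leave the hindered oxirane intact and no stereocentre is involved (the C3a descriptor changes from S to R only through CIP priorities).

**Compound list**

1 | 3-methylbut-2-en-1-ol | CC(C)=CCO | starting material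
2 | [(2R)-3,3-dimethyloxiran-2-yl]methanol | OC[C@H]1OC1(C)C | intermediate
3 | [(2R)-3,3-dimethyloxiran-2-yl]methyl 4-methylbenzenesulfonate | Cc1ccc(cc1)S(=O)(=O)OC[C@H]1OC1(C)C | intermediate
4 | prop-2-en-1-yl 3-oxobutanoate | CC(=O)CC(=O)OCC=C | starting material
5 | 1-bromo-3-methylbut-2-ene | CC(C)=CCBr | starting material
6 | prop-2-en-1-yl 2-acetyl-5-methylhex-4-enoate (racemic) | CC(=O)C(CC=C(C)C)C(=O)OCC=C | intermediate
7 | prop-2-en-1-yl 2-{3-[(2R)-3,3-dimethyloxiran-2-yl]propanoyl}-5-methylhex-4-enoate (as lithium enolate) | CC(C)=CCC(C(=O)OCC=C)C(=O)CC[C@H]1OC1(C)C | intermediate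
8 | prop-2-en-1-yl 2-[(5S)-5-(2-hydroxypropan-2-yl)oxolan-2-ylidene]-5-methylhex-4-enoate (as lithium alkoxide) | C=CCOC(=O)C(CC=C(C)C)=C1CC[C@@H](C(C)(C)O)O1 | intermediate
9 | prop-2-en-1-yl 5-methyl-2-[(5S)-5-{2-[(triethylsilyl)oxy]propan-2-yl}oxolan-2-ylidene]hex-4-enoate | C=CCOC(=O)C(CC=C(C)C)=C1CC[C@@H](C(C)(C)O[Si](CC)(CC)CC)O1 | intermediate
10 | 5-methyl-2-[(5S)-5-{2-[(triethylsilyl)oxy]propan-2-yl}oxolan-2-ylidene]hex-4-enoic acid | OC(=O)C(CC=C(C)C)=C1CC[C@@H](C(C)(C)O[Si](CC)(CC)CC)O1 | intermediate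
11 | ethoxyethyne | CCOC#C | starting material
12 | 5-methyl-2-[(5S)-5-{2-[(triethylsilyl)oxy]propan-2-yl}oxolan-2-ylidene]hex-4-enoyl chloride | ClC(=O)C(CC=C(C)C)=C1CC[C@@H](C(C)(C)O[Si](CC)(CC)CC)O1 | intermediate
13 | 5-methyl-2-[(5S)-5-{2-[(triethylsilyl)oxy]propan-2-yl}-4,5-dihydrofuran-2-yl]hexa-1,4-dien-1-one | O=C=C(CC=C(C)C)C1=CC[C@@H](C(C)(C)O[Si](CC)(CC)CC)O1 | intermediate
14 | 3-ethoxy-4-(3-methylbut-2-en-1-yl)-4-[(5S)-5-{2-[(triethylsilyl)oxy]propan-2-yl}-4,5-dihydrofuran-2-yl]cyclobut-2-en-1-one (both C4 epimers) | CCOC1=CC(=O)C1(CC=C(C)C)C2=CC[C@@H](C(C)(C)O[Si](CC)(CC)CC)O2 | intermediate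
15 | (3E)-3-ethoxy-7-methyl-4-[(5S)-5-{2-[(triethylsilyl)oxy]propan-2-yl}-4,5-dihydrofuran-2-yl]octa-1,3,6-trien-1-one | O=C=C/C(OCC)=C(/CC=C(C)C)C1=CC[C@@H](C(C)(C)O[Si](CC)(CC)CC)O1 | intermediate
16 | (2S)-6-ethoxy-7-(3-methylbut-2-en-1-yl)-2-{2-[(triethylsilyl)oxy]propan-2-yl}-3,3a-dihydro-1-benzofuran-4(2H)-one (either 3a epimer) | CCOC1=CC(=O)C2C[C@@H](C(C)(C)O[Si](CC)(CC)CC)OC2=C1CC=C(C)C | intermediate
17 | (2S)-6-ethoxy-7-(3-methylbut-2-en-1-yl)-2-{2-[(triethylsilyl)oxy]propan-2-yl}-2,3-dihydro-1-benzofuran-4-ol | CCOc1cc(O)c2C[C@@H](C(C)(C)O[Si](CC)(CC)CC)Oc2c1CC=C(C)C | intermediate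
18 | 2-methylpropanoyl chloride | CC(C)C(Cl)=O | starting material
19 | (2S)-6-ethoxy-7-(3-methylbut-2-en-1-yl)-2-{2-[(triethylsilyl)oxy]propan-2-yl}-2,3-dihydro-1-benzofuran-4-yl 2-methylpropanoate | CCOc1cc(OC(=O)C(C)C)c2C[C@@H](C(C)(C)O[Si](CC)(CC)CC)Oc2c1CC=C(C)C | intermediate
20 | (2S)-7-{[(2R)-3,3-dimethyloxiran-2-yl]methyl}-6-ethoxy-2-{2-[(triethylsilyl)oxy]propan-2-yl}-2,3-dihydro-1-benzofuran-4-yl 2-methylpropanoate | CCOc1cc(OC(=O)C(C)C)c2C[C@@H](C(C)(C)O[Si](CC)(CC)CC)Oc2c1C[C@H]3OC3(C)C | intermediate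
21 | 1-[(2S)-7-{[(2R)-3,3-dimethyloxiran-2-yl]methyl}-6-ethoxy-4-hydroxy-2-{2-[(triethylsilyl)oxy]propan-2-yl}-2,3-dihydro-1-benzofuran-5-yl]-2-methylpropan-1-one | CCOc1c(C(=O)C(C)C)c(O)c2C[C@@H](C(C)(C)O[Si](CC)(CC)CC)Oc2c1C[C@H]3OC3(C)C | intermediate
22 | (2S,3aS)-7-{[(2R)-3,3-dimethyloxiran-2-yl]methyl}-6-ethoxy-3a-(3-methylbut-2-en-1-yl)-5-(2-methylpropanoyl)-2-{2-[(triethylsilyl)oxy]propan-2-yl}-3,3a-dihydro-1-benzofuran-4(2H)-one | CCOC1=C(C(=O)C(C)C)C(=O)[C@@]2(CC=C(C)C)C[C@@H](C(C)(C)O[Si](CC)(CC)CC)OC2=C1C[C@H]3OC3(C)C | intermediate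
23 | (2S,3aS)-7-{[(2R)-3,3-dimethyloxiran-2-yl]methyl}-6-ethoxy-2-(2-hydroxypropan-2-yl)-3a-(3-methylbut-2-en-1-yl)-5-(2-methylpropanoyl)-3,3a-dihydro-1-benzofuran-4(2H)-one | CCOC1=C(C(=O)C(C)C)C(=O)[C@@]2(CC=C(C)C)C[C@@H](C(C)(C)O)OC2=C1C[C@H]3OC3(C)C | intermediate
24 | (2S,3aR)-7-{[(2R)-3,3-dimethyloxiran-2-yl]methyl}-4-hydroxy-2-(2-hydroxypropan-2-yl)-3a-(3-methylbut-2-en-1-yl)-5-(2-methylpropanoyl)-3,3a-dihydro-1-benzofuran-6(2H)-one (CNP0395488.1) | CC(C)=CC[C@]12C[C@@H](C(C)(C)O)OC1=C(C[C@H]1OC1(C)C)C(=O)C(C(=O)C(C)C)=C2O | target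

**Step count and risks**

Total steps: 10. Longest linear sequence: 9 (steps 2–10; the branch through step 1 joins at step 3 and is equally long).

Steps most likely to fail:

1. Step 9. Alkylation may go to the phenoxide oxygen or to the para carbon C7 instead of C3a, or the C2 substituent may discriminate the two faces poorly. Fallback: from 21, Pd(0)-catalysed Tsuji–Trost allylation (allyl methyl carbonate, Pd(PPh3)4, THF), in which O-allylation is reversible through re-ionisation, should give (2S,3aS)-7-{[(2R)-3,3-dimethyloxiran-2-yl]methyl}-6-ethoxy-5-(2-methylpropanoyl)-3a-(prop-2-en-1-yl)-2-{2-[(triethylsilyl)oxy]propan-2-yl}-3,3a-dihydro-1-benzofuran-4(2H)-one F1. Olefin cross-metathesis of this allyl dienone with 2-methyl-2-butene (second-generation Ru–NHC catalyst, CH2Cl2, 40 °C) turns allyl into prenyl and comes back at 22.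

2. Step 8. The radical pair may escape the solvent cage (deacylation to the phenol), or the arylmethyl oxirane may be photolysed. Fallback: from 20, bromination of the only free ring position (NBS, MeCN, 0 °C; no alkene is left at this stage) should give (2S)-5-bromo-7-{[(2R)-3,3-dimethyloxiran-2-yl]methyl}-6-ethoxy-2-{2-[(triethylsilyl)oxy]propan-2-yl}-2,3-dihydro-1-benzofuran-4-yl 2-methylpropanoate F2. Bromine–lithium exchange (t-BuLi, THF, −100 °C) then triggers an anionic ortho-Fries 1,3-O→C acyl shift and comes back at 21.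

3. Step 5. The vinylketene may oligomerise, or be intercepted by amine or chloride, before the [2+2] with the volatile ynol ether. Fallback: from 10, through acid chloride 12, with no cycloaddition:
   - C-acylation of magnesium ethyl malonate (potassium ethyl malonate, MgCl2, Et3N, MeCN) with decarboxylation should give ethyl 7-methyl-3-oxo-4-[(5S)-5-{2-[(triethylsilyl)oxy]propan-2-yl}oxolan-2-ylidene]oct-6-enoate F3.
   - O-ethylation (Et3OBF4, iPr2NEt, CH2Cl2) gives ethyl 3-ethoxy-7-methyl-4-[(5S)-5-{2-[(triethylsilyl)oxy]propan-2-yl}oxolan-2-ylidene]octa-2,6-dienoate F4.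
   - Saponification (LiOH, THF/H2O) gives 3-ethoxy-7-methyl-4-[(5S)-5-{2-[(triethylsilyl)oxy]propan-2-yl}oxolan-2-ylidene]octa-2,6-dienoic acid F5.
   - Heating this acid with 2-methylpropanoic anhydride and its sodium salt (toluene, 100 °C) forms the mixed anhydride, which loses carboxylate by 1,6-elimination to the same dienylketene 15 (classical anhydride-mediated cyclodehydration of dienoic acids to aryl esters). After 6π closure the phenol is acylated in the flask, so the fallback comes back at 19.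

**Further compounds**

F1 | step 9 | (2S,3aS)-7-{[(2R)-3,3-dimethyloxiran-2-yl]methyl}-6-ethoxy-5-(2-methylpropanoyl)-3a-(prop-2-en-1-yl)-2-{2-[(triethylsilyl)oxy]propan-2-yl}-3,3a-dihydro-1-benzofuran-4(2H)-one | CCOC1=C(C(=O)C(C)C)C(=O)[C@@]2(CC=C)C[C@@H](C(C)(C)O[Si](CC)(CC)CC)OC2=C1C[C@H]3OC3(C)C
F2 | step 8 | (2S)-5-bromo-7-{[(2R)-3,3-dimethyloxiran-2-yl]methyl}-6-ethoxy-2-{2-[(triethylsilyl)oxy]propan-2-yl}-2,3-dihydro-1-benzofuran-4-yl 2-methylpropanoate | CCOc1c(Br)c(OC(=O)C(C)C)c2C[C@@H](C(C)(C)O[Si](CC)(CC)CC)Oc2c1C[C@H]3OC3(C)C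
F3 | step 5 | ethyl 7-methyl-3-oxo-4-[(5S)-5-{2-[(triethylsilyl)oxy]propan-2-yl}oxolan-2-ylidene]oct-6-enoate | CCOC(=O)CC(=O)C(CC=C(C)C)=C1CC[C@@H](C(C)(C)O[Si](CC)(CC)CC)O1
F4 | step 5 | ethyl 3-ethoxy-7-methyl-4-[(5S)-5-{2-[(triethylsilyl)oxy]propan-2-yl}oxolan-2-ylidene]octa-2,6-dienoate | CCOC(=O)C=C(OCC)C(CC=C(C)C)=C1CC[C@@H](C(C)(C)O[Si](CC)(CC)CC)O1
F5 | step 5 | 3-ethoxy-7-methyl-4-[(5S)-5-{2-[(triethylsilyl)oxy]propan-2-yl}oxolan-2-ylidene]octa-2,6-dienoic acid | OC(=O)C=C(OCC)C(CC=C(C)C)=C1CC[C@@H](C(C)(C)O[Si](CC)(CC)CC)O1
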